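**Retrosynthetic overview**
1. Feature: C2'' of the piperidine is a benzylic amine carbon on C6 of ring A. C6 lies between O5 and O7 and para to C8a–O1, and C3''–C6'' is an unbranched four-carbon chain. Ring A plus C2'' is therefore the aldimine of a benzaldehyde symmetric about its C1–C4 axis, and the chain is a siloxydiene.
2. Ring C is cut at C4–C4a by Friedel–Crafts acylation; both positions ortho to O1 are equivalent, so only the 6-substituted isomer can form. It is cut at O1–C2 by Mitsunobu inversion of an (R)-β-hydroxy ester that brings ring B. Three benzyl ethers fall in the last step.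
3. The N-methylpiperidine goes back to the N–H piperidine (oxidative loss of a 2-methoxyphenyl group). That goes back to a dihydropyridone whose C4'' oxygen is removed through its enol triflate.
4. The dihydropyridone comes from a silver–phosphine catalysed aza-Diels–Alder reaction, which forms C2''–C3'' and N–C6'' and sets C2''.
5. Order of rings: ring A (bought), piperidine (step 4), ring B (arrives in step 12), ring C (step 14).

Key step: step 4

Assumption: the sense of induction of the silver–phosphine catalyst on this di-ortho-substituted imine cannot be fixed beforehand. The ligand is written as the L-tert-leucine-derived antipode, and its mirror image from D-tert-leucine is used instead if the first run gives the (S)-adduct.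

**Step 1**
Reactants: 1 3,5-bis(benzyloxy)phenol
Product: 3 2,6-bis(benzyloxy)-4-hydroxybenzaldehyde, via aryl iminium ion 2 (not isolated)
Conditions: POCl3 (1.3 equiv), DMF, 0 °C → rt; then ice-water
Reagents that add atoms: N,N-dimethylformamide CN(C)C=O; water O
Why: Vilsmeier–Haack formylation of 3,5-dialkoxyphenols is known to go mainly para to the free hydroxyl, between the two ether groups, and the hydrogen-bonded ortho isomer is much less polar and should be removed by chromatography.

**Step 2**
Reactants: 3 2,6-bis(benzyloxy)-4-hydroxybenzaldehyde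
Product: 4 2,6-bis(benzyloxy)-4-(triisopropylsilyloxy)benzaldehyde
Conditions: TIPSCl (1.2 equiv), imidazole (2 equiv), CH2Cl2, rt
Reagents that add atoms: triisopropylsilyl chloride CC(C)[Si](Cl)(C(C)C)C(C)C
Why: This is a standard silylation of an acidic phenol, and putting the silyl group on after the benzyl groups avoids any basic alkylation in the presence of an aryl silyl ether that is para to a formyl group and therefore base-labile.

**Step 3**
Reactants: 4 2,6-bis(benzyloxy)-4-(triisopropylsilyloxy)benzaldehyde; 5 2-methoxyaniline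
Product: 6 (E)-N-(2-methoxyphenyl)-1-[2,6-bis(benzyloxy)-4-(triisopropylsilyloxy)phenyl]methanimine
Conditions: 4 Å molecular sieves, toluene, 60 °C
Reagents that add atoms: none
Why: In this dehydrative imine condensation the sieves pull the equilibrium for the hindered, donor-rich aldehyde, and the aryl aldimine settles in the E geometry.

**Step 4**
Reactants: 6 (E)-N-(2-methoxyphenyl)-1-[2,6-bis(benzyloxy)-4-(triisopropylsilyloxy)phenyl]methanimine; 7 (E)-1-methoxy-3-(trimethylsilyloxy)buta-1,3-diene
Product: 9 (2R)-2-[2,6-bis(benzyloxy)-4-(triisopropylsilyloxy)phenyl]-1-(2-methoxyphenyl)-2,3-dihydropyridin-4(1H)-one, via amino enone 8 (not isolated)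
Conditions: AgOAc (10 mol %), (S)-2-{[2-(diphenylphosphanyl)benzylidene]amino}-N-(4-methoxyphenyl)-3,3-dimethylbutanamide (10 mol %), i-PrOH (1.1 equiv), 7 (2 equiv), THF, 4 °C; then 1 M HCl, 0 °C
Reagents that add atoms: none
Why: The imine binds the AgOAc–phosphine complex through its nitrogen and the anisyl oxygen, the CH2 terminus of diene 7 attacks the imine carbon in a Mannich step (C2''–C3''), and i-PrOH takes up the silyl group and releases amino enone 8 and the catalyst. On acid work-up the aniline nitrogen adds to the methoxy-bearing enone carbon in a 6-endo-trig closure (N–C6'') and methanol leaves, which gives the vinylogous amide ring. The closest known reaction type is the silver–phosphine catalysed enantioselective aza-Diels–Alder reaction of N-(2-methoxyphenyl) aryl aldimines with this same diene. C2'' is the only new stereocentre, and it is set by the chiral phosphine, which leaves one face of the chelated (E)-imine open. No choice arises on ring A because the aryl group of 6 is symmetric about its C1–C4 axis, and the polarity of the diene fixes the orientation of the addition. The three donor oxygens and the two ortho benzyloxy groups lower the reactivity, which is met by a raised catalyst loading, excess diene and a longer time rather than by heat.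

**Step 5**
Reactants: 9 (2R)-2-[2,6-bis(benzyloxy)-4-(triisopropylsilyloxy)phenyl]-1-(2-methoxyphenyl)-2,3-dihydropyridin-4(1H)-one
Product: 11 (2R)-2-[2,6-bis(benzyloxy)-4-(triisopropylsilyloxy)phenyl]-1-(2-methoxyphenyl)-1,2,3,6-tetrahydropyridin-4-yl trifluoromethanesulfonate, via lithium enolate 10 (not isolated)
Conditions: LiBH(s-Bu)3 (1.2 equiv), THF, −78 °C; then N-(5-chloropyridin-2-yl)triflimide (1.3 equiv), −78 → 0 °C; then H2O
Reagents that add atoms: N-(5-chloropyridin-2-yl)-1,1,1-trifluoro-N-(trifluoromethylsulfonyl)methanesulfonamide O=S(=O)(N(c1ccc(Cl)cn1)S(=O)(=O)C(F)(F)F)C(F)(F)F; LiBH(s-Bu)3 [Li+].CCC(C)[BH-](C(C)CC)C(C)CC (its lithium stands only in 10)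
Why: Conjugate hydride addition at C6'' of the dihydropyridone gives the C4''=C5'' enolate regiospecifically, and O-triflation traps it cold, so a free β-amino ketone that could racemise C2'' by retro-Michael or retro-Mannich opening is never present.

**Step 6**
Reactants: 11 (2R)-2-[2,6-bis(benzyloxy)-4-(triisopropylsilyloxy)phenyl]-1-(2-methoxyphenyl)-1,2,3,6-tetrahydropyridin-4-yl trifluoromethanesulfonate
Product: 12 (2R)-2-[2,6-bis(benzyloxy)-4-(triisopropylsilyloxy)phenyl]-1-(2-methoxyphenyl)piperidine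
Conditions: H2 (1 atm), PtO2 (10 mol %), Li2CO3 (2 equiv), EtOAc, rt
Reagents that add atoms: none
Why: Hydrogenolysis and hydrogenation of an enol triflate over platinum removes the C4'' oxygen and saturates the ring, platinum being a poor catalyst for cleaving aryl benzyl ethers and benzylic C–N bonds, while Li2CO3 takes up the triflic acid.

**Step 7**
Reactants: 12 (2R)-2-[2,6-bis(benzyloxy)-4-(triisopropylsilyloxy)phenyl]-1-(2-methoxyphenyl)piperidine
Product: 13 (2R)-2-[2,6-bis(benzyloxy)-4-(triisopropylsilyloxy)phenyl]piperidine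
Conditions: (NH4)2Ce(NO3)6 (2.2 equiv), MeCN/H2O 4:1, 0 °C; basic work-up
Reagents that add atoms: none
Why: In this oxidative N-dearylation the tertiary anisidine is by far the most easily oxidised group, water attacks its oxidised ring, the quinone iminium ion hydrolyses to the secondary amine, and protonation of that amine in the acidic medium, together with the limited amount of oxidant, should spare ring A and C2''.

**Step 8**
Reactants: 13 (2R)-2-[2,6-bis(benzyloxy)-4-(triisopropylsilyloxy)phenyl]piperidine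
Product: 15 (2R)-2-[2,6-bis(benzyloxy)-4-(triisopropylsilyloxy)phenyl]-1-methylpiperidine, via methylideneiminium ion 14 (not isolated)
Conditions: 37% aq. HCHO (3 equiv), NaBH(OAc)3 (2 equiv), ClCH2CH2Cl, rt
Reagents that add atoms: formaldehyde C=O
Why: This reductive amination works because formaldehyde is small enough for the hindered amine, and the method stops at the tertiary amine without quaternisation.

**Step 9**
Reactants: 15 (2R)-2-[2,6-bis(benzyloxy)-4-(triisopropylsilyloxy)phenyl]-1-methylpiperidine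
Product: 16 3,5-bis(benzyloxy)-4-[(2R)-1-methylpiperidin-2-yl]phenol
Conditions: Bu4NF (1.2 equiv), AcOH (1.2 equiv), THF, 0 °C
Reagents that add atoms: none
Why: Fluoride cleaves the aryl silyl ether, acetic acid buffers the phenoxide, and the benzyl ethers and the amine are inert.

**Step 10**
Reactants: 17 1-[4-(benzyloxy)phenyl]ethanone; 18 diallyl carbonate
Product: 19 prop-2-enyl 3-[4-(benzyloxy)phenyl]-3-oxopropanoate
Conditions: NaH (2.2 equiv), THF, reflux; then AcOH
Reagents that add atoms: none
Why: This crossed Claisen condensation of the ketone enolate with a carbonate is driven by deprotonation of the β-keto ester formed.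

**Step 11**
Reactants: 19 prop-2-enyl 3-[4-(benzyloxy)phenyl]-3-oxopropanoate
Product: 20 prop-2-enyl (3R)-3-[4-(benzyloxy)phenyl]-3-hydroxypropanoate
Conditions: RuCl[(R,R)-TsDPEN](p-cymene) (1 mol %), HCO2H/Et3N 5:2, CH2Cl2, 30 °C
Reagents that add atoms: none
Why: In this asymmetric transfer hydrogenation of an aryl β-keto ester the (R,R)-catalyst, which reduces aryl ketones to (R)-carbinols through the aryl/arene-ligand contact, sets the (R)-centre, and the allyl ester and benzyl ether are not touched.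

**Step 12**
Reactants: 16 3,5-bis(benzyloxy)-4-[(2R)-1-methylpiperidin-2-yl]phenol; 20 prop-2-enyl (3R)-3-[4-(benzyloxy)phenyl]-3-hydroxypropanoate
Product: 21 prop-2-enyl (3S)-3-[4-(benzyloxy)phenyl]-3-{3,5-bis(benzyloxy)-4-[(2R)-1-methylpiperidin-2-yl]phenoxy}propanoate
Conditions: 20 (2 equiv), PPh3 (2 equiv), DIAD (2 equiv, slow addition), toluene, 0 °C → rt
Reagents that add atoms: none
Why: In this Mitsunobu etherification the unhindered phenoxide displaces the oxyphosphonium group by SN2 with inversion, (R) to (S), which sets the future C2; the β-ester group offsets the cation-stabilising para-benzyloxy group, the non-polar solvent disfavours ionisation, and elimination to the cinnamate consumes only the cheap partner 20, which is used in excess.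

**Step 13**
Reactants: 21 prop-2-enyl (3S)-3-[4-(benzyloxy)phenyl]-3-{3,5-bis(benzyloxy)-4-[(2R)-1-methylpiperidin-2-yl]phenoxy}propanoate
Product: 22 (3S)-3-[4-(benzyloxy)phenyl]-3-{3,5-bis(benzyloxy)-4-[(2R)-1-methylpiperidin-2-yl]phenoxy}propanoic acid
Conditions: Pd(PPh3)4 (5 mol %), morpholine (3 equiv), THF, rt
Reagents that add atoms: none
Why: Tsuji–Trost deallylation with zerovalent palladium and an amine as allyl acceptor frees the acid under nearly neutral conditions, which avoids the E1cB loss of aryloxide that hydroxide could trigger in a β-aryloxy ester.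

**Step 14**
Reactants: 22 (3S)-3-[4-(benzyloxy)phenyl]-3-{3,5-bis(benzyloxy)-4-[(2R)-1-methylpiperidin-2-yl]phenoxy}propanoic acid
Product: 24 (2S)-5,7-bis(benzyloxy)-2-[4-(benzyloxy)phenyl]-6-[(2R)-1-methylpiperidin-2-yl]-2,3-dihydrochromen-4-one, via mixed anhydride 23 (not isolated)
Conditions: (CF3CO)2O (3 equiv), CH2Cl2, 0 °C; then cold aq. NaHCO3
Reagents that add atoms: trifluoroacetic anhydride O=C(OC(=O)C(F)(F)F)C(F)(F)F (its acyl group stands only in 23)
Why: This intramolecular Friedel–Crafts acylation attacks a carbon that is ortho, ortho and para to three oxygens, so the six-membered ring should close at 0 °C in dilute acid before the benzylic ether can ionise; the two positions ortho to O1 are equivalent, so only the 6-piperidinyl isomer can form, and the amine stays protonated throughout (zwitterion, then trifluoroacetate salt), so it is not acylated.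

**Step 15**
Reactants: 24 (2S)-5,7-bis(benzyloxy)-2-[4-(benzyloxy)phenyl]-6-[(2R)-1-methylpiperidin-2-yl]-2,3-dihydrochromen-4-one
Product: 25 (2S)-5,7-dihydroxy-2-(4-hydroxyphenyl)-6-[(2R)-1-methylpiperidin-2-yl]-2,3-dihydrochromen-4-one
Conditions: H2 (1 atm), 10% Pd/C, AcOH (2 equiv), EtOAc/MeOH, rt; then pH 7 buffer, rt or below
Reagents that add atoms: none
Why: Hydrogenolysis of the three aryl benzyl ethers should outrun cleavage of the hindered benzylic C2''–N and C2–O1 bonds, and acetic acid keeps the amine protonated, so the free phenols do not meet an internal base that would open ring C (loss of C2 configuration or Wessely–Moser 6/8 isomerisation).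

**Compound list**
1 | 3,5-bis(benzyloxy)phenol | Oc1cc(OCc2ccccc2)cc(OCc2ccccc2)c1 | starting material
2 | {[2,6-bis(benzyloxy)-4-hydroxyphenyl]methylidene}dimethylammonium ion | C[N+](C)=Cc1c(OCc2ccccc2)cc(O)cc1OCc1ccccc1 | intermediate
3 | 2,6-bis(benzyloxy)-4-hydroxybenzaldehyde | O=Cc1c(OCc2ccccc2)cc(O)cc1OCc1ccccc1 | intermediate
4 | 2,6-bis(benzyloxy)-4-(triisopropylsilyloxy)benzaldehyde | O=Cc1c(OCc2ccccc2)cc(O[Si](C(C)C)(C(C)C)C(C)C)cc1OCc1ccccc1 | intermediate
5 | 2-methoxyaniline | COc1ccccc1N | starting material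
6 | (E)-N-(2-methoxyphenyl)-1-[2,6-bis(benzyloxy)-4-(triisopropylsilyloxy)phenyl]methanimine | COc1ccccc1/N=C/c1c(OCc2ccccc2)cc(O[Si](C(C)C)(C(C)C)C(C)C)cc1OCc1ccccc1 | intermediate
7 | (E)-1-methoxy-3-(trimethylsilyloxy)buta-1,3-diene | CO/C=C/C(=C)O[Si](C)(C)C | starting material
8 | (1E,5R)-5-[2,6-bis(benzyloxy)-4-(triisopropylsilyloxy)phenyl]-1-methoxy-5-(2-methoxyanilino)pent-1-en-3-one | CO/C=C/C(=O)C[C@@H](Nc1ccccc1OC)c1c(OCc2ccccc2)cc(O[Si](C(C)C)(C(C)C)C(C)C)cc1OCc1ccccc1 | intermediate
9 | (2R)-2-[2,6-bis(benzyloxy)-4-(triisopropylsilyloxy)phenyl]-1-(2-methoxyphenyl)-2,3-dihydropyridin-4(1H)-one | COc1ccccc1N1C=CC(=O)C[C@@H]1c1c(OCc2ccccc2)cc(O[Si](C(C)C)(C(C)C)C(C)C)cc1OCc1ccccc1 | intermediate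
10 | lithium (2R)-2-[2,6-bis(benzyloxy)-4-(triisopropylsilyloxy)phenyl]-1-(2-methoxyphenyl)-1,2,3,6-tetrahydropyridin-4-olate | [Li+].[O-]C1=CCN(c2ccccc2OC)[C@@H](c2c(OCc3ccccc3)cc(O[Si](C(C)C)(C(C)C)C(C)C)cc2OCc2ccccc2)C1 | intermediate
11 | (2R)-2-[2,6-bis(benzyloxy)-4-(triisopropylsilyloxy)phenyl]-1-(2-methoxyphenyl)-1,2,3,6-tetrahydropyridin-4-yl trifluoromethanesulfonate | O=S(=O)(OC1=CCN(c2ccccc2OC)[C@@H](c2c(OCc3ccccc3)cc(O[Si](C(C)C)(C(C)C)C(C)C)cc2OCc2ccccc2)C1)C(F)(F)F | intermediate
12 | (2R)-2-[2,6-bis(benzyloxy)-4-(triisopropylsilyloxy)phenyl]-1-(2-methoxyphenyl)piperidine | COc1ccccc1N1CCCC[C@@H]1c1c(OCc2ccccc2)cc(O[Si](C(C)C)(C(C)C)C(C)C)cc1OCc1ccccc1 | intermediate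
13 | (2R)-2-[2,6-bis(benzyloxy)-4-(triisopropylsilyloxy)phenyl]piperidine | N1CCCC[C@@H]1c1c(OCc2ccccc2)cc(O[Si](C(C)C)(C(C)C)C(C)C)cc1OCc1ccccc1 | intermediate
14 | (2R)-2-[2,6-bis(benzyloxy)-4-(triisopropylsilyloxy)phenyl]-1-methylidenepiperidin-1-ium ion | C=[N+]1CCCC[C@@H]1c1c(OCc2ccccc2)cc(O[Si](C(C)C)(C(C)C)C(C)C)cc1OCc1ccccc1 | intermediate
15 | (2R)-2-[2,6-bis(benzyloxy)-4-(triisopropylsilyloxy)phenyl]-1-methylpiperidine | CN1CCCC[C@@H]1c1c(OCc2ccccc2)cc(O[Si](C(C)C)(C(C)C)C(C)C)cc1OCc1ccccc1 | intermediate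
16 | 3,5-bis(benzyloxy)-4-[(2R)-1-methylpiperidin-2-yl]phenol | CN1CCCC[C@@H]1c1c(OCc2ccccc2)cc(O)cc1OCc1ccccc1 | intermediate
17 | 1-[4-(benzyloxy)phenyl]ethanone | CC(=O)c1ccc(OCc2ccccc2)cc1 | starting material
18 | diallyl carbonate | C=CCOC(=O)OCC=C | starting material
19 | prop-2-enyl 3-[4-(benzyloxy)phenyl]-3-oxopropanoate | C=CCOC(=O)CC(=O)c1ccc(OCc2ccccc2)cc1 | intermediate
20 | prop-2-enyl (3R)-3-[4-(benzyloxy)phenyl]-3-hydroxypropanoate | C=CCOC(=O)C[C@@H](O)c1ccc(OCc2ccccc2)cc1 | intermediate
21 | prop-2-enyl (3S)-3-[4-(benzyloxy)phenyl]-3-{3,5-bis(benzyloxy)-4-[(2R)-1-methylpiperidin-2-yl]phenoxy}propanoate | CN1CCCC[C@@H]1c1c(OCc2ccccc2)cc(O[C@@H](CC(=O)OCC=C)c2ccc(OCc3ccccc3)cc2)cc1OCc1ccccc1 | intermediate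
22 | (3S)-3-[4-(benzyloxy)phenyl]-3-{3,5-bis(benzyloxy)-4-[(2R)-1-methylpiperidin-2-yl]phenoxy}propanoic acid | CN1CCCC[C@@H]1c1c(OCc2ccccc2)cc(O[C@@H](CC(=O)O)c2ccc(OCc3ccccc3)cc2)cc1OCc1ccccc1 | intermediate
23 | mixed anhydride of 22 with trifluoroacetic acid | CN1CCCC[C@@H]1c1c(OCc2ccccc2)cc(O[C@@H](CC(=O)OC(=O)C(F)(F)F)c2ccc(OCc3ccccc3)cc2)cc1OCc1ccccc1 | intermediate
24 | (2S)-5,7-bis(benzyloxy)-2-[4-(benzyloxy)phenyl]-6-[(2R)-1-methylpiperidin-2-yl]-2,3-dihydrochromen-4-one | CN1CCCC[C@@H]1c1c(OCc2ccccc2)cc2c(c1OCc1ccccc1)C(=O)C[C@@H](c1ccc(OCc3ccccc3)cc1)O2 | intermediate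
25 | (2S)-5,7-dihydroxy-2-(4-hydroxyphenyl)-6-[(2R)-1-methylpiperidin-2-yl]-2,3-dihydrochromen-4-one | CN1CCCC[C@@H]1c1c(O)cc2c(c1O)C(=O)C[C@@H](c1ccc(O)cc1)O2 | target

**Step count**
- Total steps: 15.
- Longest linear sequence: 13 (steps 1–9 and 12–15).
- Steps 10 and 11 form the side branch.

**Steps most likely to fail**

Step 4. The Mannich addition to the donor-rich, di-ortho-substituted imine may be so slow that protodesilylation of the diene overtakes it. Binding of an ortho benzyloxy oxygen to silver may also loosen the chelate and erode facial selectivity.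
- The fallback sets out from 6 and 7 and gives up catalyst control.
- A hard Lewis acid (Yb(OTf)3, 10 mol %, MeCN, 0 °C, then dilute HCl) activates even donor-rich imines and should give the racemic dihydropyridone F1.
- Preparative chromatography on a chiral stationary phase separates 9 from its (S)-enantiomer F2.
- The route is rejoined at 9.

Step 12. β-Elimination of the activated alcohol to the cinnamate may outrun substitution, and partial ionisation at the para-alkoxybenzylic carbon may erode the inversion.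
- The fallback sets out from 15 and builds ring C through a chalcone.
- Friedel–Crafts acetylation of the free ring A position (AcOH, (CF3CO)2O, CH2Cl2) gives the silylated acetophenone F3.
- Bu4NF/AcOH frees the ortho-hydroxyacetophenone F4.
- Claisen–Schmidt condensation with commercial 4-(benzyloxy)benzaldehyde (KOH, EtOH) gives the 2'-hydroxychalcone F5.
- Oxa-Michael closure (NaOAc, EtOH, reflux) gives 24 together with its (2R)-epimer F6.
- Because C2'' is fixed, the two are diastereomers. They are separated by chromatography, and F6 is re-equilibrated under the same conditions and recycled.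
- The route is rejoined at 24.

Step 7. Oxidation at the α-C–H bonds of the tertiary arylamine, or of the trialkoxy ring A and its benzylic C2''–H, may compete with attack of water on the anisyl ring.
- The fallback avoids any N-aryl group and any oxidant, and sets out from 4.
- Condensation with (S)-tert-butanesulfinamide (Ti(OEt)4, THF) gives the sulfinyl aldimine F7.
- (4-Chlorobutyl)magnesium bromide F8 is made from 1-bromo-4-chlorobutane and magnesium. It adds in CH2Cl2/toluene at −48 °C through the closed magnesium-bridged chair to give the (R)-configured chloro sulfinamide F9, and the minor diastereomer is removed by chromatography.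
- KN(SiMe3)2 in THF closes the ring by 6-exo-tet N-alkylation to the N-sulfinylpiperidine F10.
- HCl in MeOH removes the auxiliary.
- The route is rejoined at 13.

**Further compounds**
F1 | step 4 | rac-2-[2,6-bis(benzyloxy)-4-(triisopropylsilyloxy)phenyl]-1-(2-methoxyphenyl)-2,3-dihydropyridin-4(1H)-one | COc1ccccc1N1C=CC(=O)CC1c1c(OCc2ccccc2)cc(O[Si](C(C)C)(C(C)C)C(C)C)cc1OCc1ccccc1
F2 | step 4 | (2S)-2-[2,6-bis(benzyloxy)-4-(triisopropylsilyloxy)phenyl]-1-(2-methoxyphenyl)-2,3-dihydropyridin-4(1H)-one | COc1ccccc1N1C=CC(=O)C[C@H]1c1c(OCc2ccccc2)cc(O[Si](C(C)C)(C(C)C)C(C)C)cc1OCc1ccccc1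
F3 | step 12 | 1-{2,4-bis(benzyloxy)-3-[(2R)-1-methylpiperidin-2-yl]-6-(triisopropylsilyloxy)phenyl}ethanone | CN1CCCC[C@@H]1c1c(OCc2ccccc2)cc(O[Si](C(C)C)(C(C)C)C(C)C)c(C(C)=O)c1OCc1ccccc1
F4 | step 12 | 1-{2,4-bis(benzyloxy)-6-hydroxy-3-[(2R)-1-methylpiperidin-2-yl]phenyl}ethanone | CN1CCCC[C@@H]1c1c(OCc2ccccc2)cc(O)c(C(C)=O)c1OCc1ccccc1
F5 | step 12 | (E)-1-{2,4-bis(benzyloxy)-6-hydroxy-3-[(2R)-1-methylpiperidin-2-yl]phenyl}-3-[4-(benzyloxy)phenyl]prop-2-en-1-one | CN1CCCC[C@@H]1c1c(OCc2ccccc2)cc(O)c(C(=O)/C=C/c2ccc(OCc3ccccc3)cc2)c1OCc1ccccc1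
F6 | step 12 | (2R)-5,7-bis(benzyloxy)-2-[4-(benzyloxy)phenyl]-6-[(2R)-1-methylpiperidin-2-yl]-2,3-dihydrochromen-4-one | CN1CCCC[C@@H]1c1c(OCc2ccccc2)cc2c(c1OCc1ccccc1)C(=O)C[C@H](c1ccc(OCc3ccccc3)cc1)O2
F7 | step 7 | (S)-N-{(E)-[2,6-bis(benzyloxy)-4-(triisopropylsilyloxy)phenyl]methylidene}-2-methylpropane-2-sulfinamide | CC(C)(C)[S@](=O)/N=C/c1c(OCc2ccccc2)cc(O[Si](C(C)C)(C(C)C)C(C)C)cc1OCc1ccccc1
F8 | step 7 | (4-chlorobutyl)magnesium bromide | ClCCCC[Mg]Br
F9 | step 7 | (S)-N-{(1R)-1-[2,6-bis(benzyloxy)-4-(triisopropylsilyloxy)phenyl]-5-chloropentyl}-2-methylpropane-2-sulfinamide | CC(C)(C)[S@](=O)N[C@H](CCCCCl)c1c(OCc2ccccc2)cc(O[Si](C(C)C)(C(C)C)C(C)C)cc1OCc1ccccc1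
F10 | step 7 | (2R)-2-[2,6-bis(benzyloxy)-4-(triisopropylsilyloxy)phenyl]-1-[(S)-tert-butylsulfinyl]piperidine | CC(C)(C)[S@](=O)N1CCCC[C@@H]1c1c(OCc2ccccc2)cc(O[Si](C(C)C)(C(C)C)C(C)C)cc1OCc1ccccc1
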